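Ring B (C5–C10, eremophilane numbering) carries the C8 ketone next to the C9 ester oxygen and is fused to ring A at quaternary C5 and C10. This pattern is read as the trace of a 2-silyloxy diene (C7=C8–C9=C10) and an isopropenyl-type dienophile (C5=C6) joined by the C1–C4 chain, which already holds the C3 angelate and C4 methyl. One thermal intramolecular Diels–Alder reaction of this acyclic silyloxy tetraene forms C6–C7 and C5–C10, closes both rings, sets the cis ring fusion and leaves a regiodefined C8=C9 silyl enol ether for Rubottom oxygenation at C9. Senecioylation and a final equilibration of C7 complete the route.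

Key step: step 6

Remark: locants follow eremophilane numbering (decalin C1–C10, C5 methyl = C14, C4 methyl = C15, isopropenyl C11–C13; β is the face of the C5 methyl); (R)-TRIP is assumed to direct allylboration to the aldehyde Re face, so (S)-TRIP is specified, and the antipode would be used if the sense were the reverse.

Step 1
Reactants: 1 (Z)-2-bromobut-2-ene; 2 2-(chloromethyl)-4,4,5,5-tetramethyl-1,3,2-dioxaborolane
Product: 5 (Z)-4,4,5,5-tetramethyl-2-(2-methylbut-2-en-1-yl)-1,3,2-dioxaborolane, via but-2-en-2-yllithium 3 (not isolated), via lithium boronate complex 4 (not isolated)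
Conditions: t-BuLi (2.0 equiv), Et2O, −78 °C; then 2, −78 °C → rt
Reagents that add atoms: none
Why: Bromine–lithium exchange with retention of alkene geometry, then a Matteson-type homologation (boronate formation and 1,2-migration of the alkenyl group with loss of chloride), should give the allylboronate with the terminal methyl cis to CH2B.

Step 2
Reactants: 5 (Z)-4,4,5,5-tetramethyl-2-(2-methylbut-2-en-1-yl)-1,3,2-dioxaborolane; 6 pent-4-ynal
Product: 8 (3R,4R)-2,3-dimethyloct-1-en-7-yn-4-ol, via O-boryl homoallyl ether 7 (not isolated)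
Conditions: (S)-TRIP [(S)-3,3'-bis(2,4,6-triisopropylphenyl)-1,1'-binaphthyl-2,2'-diyl hydrogen phosphate] (5 mol %), toluene, −30 → 0 °C; then aqueous NaHCO3
Reagents that add atoms: none
Why: Chiral-phosphoric-acid-catalysed allylboration through a closed chair transition state, in which the (Z)-γ-methyl is axial and gives the syn relationship while the catalyst selects the aldehyde Si face, should set the carbinol carbon (future C3) and the methyl-bearing carbon (future C4) both as R.

Step 3
Reactants: 8 (3R,4R)-2,3-dimethyloct-1-en-7-yn-4-ol; 9 angelic acid [(2Z)-2-methylbut-2-enoic acid]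
Product: 11 (3R,4R)-2,3-dimethyloct-1-en-7-yn-4-yl (2Z)-2-methylbut-2-enoate, via mixed anhydride 10 (not isolated)
Conditions: 9, 2,4,6-Cl3C6H2COCl, Et3N, toluene, rt; then 8, toluene, 80 °C
Reagents that add atoms: none
Why: Yamaguchi esterification acylates the hydroxyl oxygen without touching the C–O bond (retention), and the DMAP-free mixed-anhydride protocol is the established way to transfer an angeloyl group without Z-to-E isomerisation.

Step 4
Reactants: 11 (3R,4R)-2,3-dimethyloct-1-en-7-yn-4-yl (2Z)-2-methylbut-2-enoate; 12 3-methylbut-2-enoyl chloride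
Product: 14 (5E,9R,10R)-2,10,11-trimethyl-4-oxododeca-2,5,11-trien-9-yl (2Z)-2-methylbut-2-enoate, via alkenylzirconocene chloride 13 (not isolated)
Conditions: Cp2Zr(H)Cl (1.2 equiv), CH2Cl2, rt; then 12, CuBr·SMe2 (10 mol %), THF, 0 °C → rt
Reagents that add atoms: none
Why: syn-Hydrozirconation of the terminal alkyne (much faster than reaction at the 1,1-disubstituted alkene or the ester) puts zirconium on the terminal carbon, and copper-catalysed acylation of the alkenylzirconocene with the acid chloride should give the (E)-enone with retention of geometry.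

Step 5
Reactants: 14 (5E,9R,10R)-2,10,11-trimethyl-4-oxododeca-2,5,11-trien-9-yl (2Z)-2-methylbut-2-enoate
Product: 16 (3Z,5E,9R,10R)-2,10,11-trimethyl-4-[(triethylsilyl)oxy]dodeca-1,3,5,11-tetraen-9-yl (2Z)-2-methylbut-2-enoate, via lithium dienolate 15 (not isolated)
Conditions: LiN(SiMe3)2 (1.1 equiv), Et3SiCl (1.3 equiv), THF, −78 °C
Reagents that add atoms: chlorotriethylsilane, CC[Si](Cl)(CC)CC
Why: Kinetic γ-deprotonation of the methyl group cis to the carbonyl through the lithium-chelated s-cis enone (the future C1 methylene lies across the E double bond and cannot reach this cyclic transition state, and the ester is far less acidic) should give the dienolate with oxygen cis to the new isopropenyl group, which O-silylation traps as the (3Z) silyl dienol ether.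

Step 6
Reactants: 16 (3Z,5E,9R,10R)-2,10,11-trimethyl-4-[(triethylsilyl)oxy]dodeca-1,3,5,11-tetraen-9-yl (2Z)-2-methylbut-2-enoate
Product: 17 3α-angeloyloxy-8-(triethylsilyloxy)-7βH,10βH-eremophila-8,11-diene (cis-fused; 4β- and 5β-methyl; isopropenyl α at C7)
Conditions: toluene (0.005 M), BHT (cat.), silylated sealed tube, 200 °C
Reagents that add atoms: none
Why: A thermal, concerted (asynchronous) suprafacial [4+2] cycloaddition joins the s-cis 2-silyloxy diene C7=C8–C9=C10 to the tethered, unactivated 1,1-disubstituted alkene C5=C6; the closest known reaction type is the type 1 intramolecular Diels–Alder reaction of (E)-1,7,9-decatrienes bearing 2-silyloxy dienes. Ring B is closed by both new bonds as the cyclohexene of the cycloaddition (C8=C9 remains as a regiodefined silyl enol ether), and ring A is closed by the C5–C10 bond in the fused mode, the C1–C4 chain linking diene terminus C10 to the internal dienophile carbon C5. The cis fusion (C5 methyl and H10 syn) should result from the endo orientation of the tether, which keeps the C5 methyl out from under C8/C9 and lets the C1–C2 bond sit synclinal to C9=C10, where C9 bears only hydrogen. The configuration of C5/C10 relative to C3/C4 should result from a chair-like tether with the C3 angelate and C4 methyl equatorial, which places the C5 methyl axial on ring A and therefore cis to the C4 methyl. C7 is fixed by diene geometry: the isopropenyl group is in the outside position (enol ether oxygen cis to it) and so ends up cis to C1, that is 7α, which is accepted here and corrected in step 9. The step needs endo-tether (cis) over exo-tether (trans) selectivity, expected to be modest, and a clean thermal window; the substrate offers the exo preference of the angular methyl, a diene with no inside alkyl group (so no 1,5-hydrogen shift), and a (3Z) enol ether that rules out 6π-electrocyclisation of the triene.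

Step 7
Reactants: 17 3α-angeloyloxy-8-(triethylsilyloxy)-7βH,10βH-eremophila-8,11-diene
Product: 19 3α-angeloyloxy-9β-hydroxy-7βH,10βH-eremophil-11-en-8-one, via silyloxy epoxide 18 (not isolated)
Conditions: dimethyldioxirane, acetone/CH2Cl2, −78 °C; then AcOH, THF/H2O, 0 °C
Reagents that add atoms: dimethyldioxirane, CC1(C)OO1
Why: Rubottom oxidation: the electron-rich C8=C9 silyl enol ether should be epoxidised far faster than the isopropenyl and angelate double bonds and from the β face (anti to the C10–C1 bond, the 7α-isopropenyl group and the concave side of the cis-decalin), so that hydrolytic opening gives the C8 ketone with the 9β-hydroxyl (9R).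

Step 8
Reactants: 19 3α-angeloyloxy-9β-hydroxy-7βH,10βH-eremophil-11-en-8-one; 12 3-methylbut-2-enoyl chloride
Product: 20 3α-angeloyloxy-9β-senecioyloxy-7βH,10βH-eremophil-11-en-8-one (C7 epimer of the target)
Conditions: pyridine, DMAP (cat.), CH2Cl2, 0 °C
Reagents that add atoms: none
Why: Nucleophile-catalysed O-acylation of the secondary α-ketol with the acid chloride under mild amine base should keep the senecioyl double bond conjugated and leave the stereocentres untouched.

Step 9
Reactants: 20 3α-angeloyloxy-9β-senecioyloxy-7βH,10βH-eremophil-11-en-8-one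
Product: 21 3α-angeloyloxy-9β-senecioyloxy-7αH,10βH-eremophil-11-en-8-one, (1R,3R,4aR,5R,6R,8aS)-4a,5-dimethyl-6-{[(2Z)-2-methylbut-2-enoyl]oxy}-2-oxo-3-(prop-1-en-2-yl)decahydronaphthalen-1-yl 3-methylbut-2-enoate
Conditions: DBU (0.2 equiv), toluene, 0 °C → rt
Reagents that add atoms: none
Why: Base-mediated epimerisation through the C7 enolate under thermodynamic control: the 7α-isopropenyl group is syn-axial to the C5–C4 bond, whereas kinetic α-reprotonation at C7 from the α face gives the all-equatorial 7β-isopropenyl (7R) epimer and keeps the double bond out of conjugation (C9, also enolisable, already holds the favoured equatorial acyloxy group).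

Compound list
1 | (Z)-2-bromobut-2-ene | C/C=C(/C)Br | starting material
2 | 2-(chloromethyl)-4,4,5,5-tetramethyl-1,3,2-dioxaborolane | ClCB1OC(C)(C)C(C)(C)O1 | starting material
3 | but-2-en-2-yllithium, methyl groups trans (geometry of 1 retained) | C/C=C(/C)[Li] | intermediate
4 | lithium (but-2-en-2-yl)(chloromethyl)(pinacolato)borate | [Li+].C/C=C(/C)[B-]1(CCl)OC(C)(C)C(C)(C)O1 | intermediate
5 | (Z)-4,4,5,5-tetramethyl-2-(2-methylbut-2-en-1-yl)-1,3,2-dioxaborolane | C/C=C(/C)CB1OC(C)(C)C(C)(C)O1 | intermediate
6 | pent-4-ynal | C#CCCC=O | starting material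
7 | 2-{[(3R,4R)-2,3-dimethyloct-1-en-7-yn-4-yl]oxy}-4,4,5,5-tetramethyl-1,3,2-dioxaborolane | C=C(C)[C@@H](C)[C@H](OB1OC(C)(C)C(C)(C)O1)CCC#C | intermediate
8 | (3R,4R)-2,3-dimethyloct-1-en-7-yn-4-ol (3,4-syn) | C=C(C)[C@@H](C)[C@H](O)CCC#C | intermediate
9 | angelic acid, (2Z)-2-methylbut-2-enoic acid | C/C=C(/C)C(=O)O | starting material
10 | (2Z)-2-methylbut-2-enoic 2,4,6-trichlorobenzoic anhydride | C/C=C(/C)C(=O)OC(=O)c1c(Cl)cc(Cl)cc1Cl | intermediate
11 | (3R,4R)-2,3-dimethyloct-1-en-7-yn-4-yl (2Z)-2-methylbut-2-enoate | C=C(C)[C@@H](C)[C@H](OC(=O)/C(C)=C\C)CCC#C | intermediate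
12 | 3-methylbut-2-enoyl chloride (senecioyl chloride) | CC(C)=CC(=O)Cl | starting material
13 | [(1E,5R,6R)-6,7-dimethyl-5-{[(2Z)-2-methylbut-2-enoyl]oxy}octa-1,7-dien-1-yl]zirconocene chloride | C=C(C)[C@@H](C)[C@H](OC(=O)/C(C)=C\C)CC/C=C/[Zr](Cl)(C1C=CC=C1)C1C=CC=C1 | intermediate
14 | (5E,9R,10R)-2,10,11-trimethyl-4-oxododeca-2,5,11-trien-9-yl (2Z)-2-methylbut-2-enoate | C=C(C)[C@@H](C)[C@H](OC(=O)/C(C)=C\C)CC/C=C/C(=O)C=C(C)C | intermediate
15 | lithium (3Z,5E)-dienolate of 14 (O–Li on the former ketone carbon, oxygen cis to isopropenyl) | C=C(C)[C@@H](C)[C@H](OC(=O)/C(C)=C\C)CC/C=C/C(O[Li])=C/C(C)=C | intermediate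
16 | (3Z,5E,9R,10R)-2,10,11-trimethyl-4-[(triethylsilyl)oxy]dodeca-1,3,5,11-tetraen-9-yl (2Z)-2-methylbut-2-enoate | C=C(C)[C@@H](C)[C@H](OC(=O)/C(C)=C\C)CC/C=C/C(O[Si](CC)(CC)CC)=C/C(C)=C | intermediate
17 | 3α-angeloyloxy-8-(triethylsilyloxy)-7βH,10βH-eremophila-8,11-diene (cis-fused, 4β,5β-dimethyl, 7α-isopropenyl) | C=C(C)[C@@H]1C[C@@]2(C)[C@H](CC[C@@H](OC(=O)/C(C)=C\C)[C@@H]2C)C=C1O[Si](CC)(CC)CC | intermediate
18 | 8β,9β-epoxide of 17 (8-triethylsilyloxy oxirane) | C=C(C)[C@@H]1C[C@@]2(C)[C@H](CC[C@@H](OC(=O)/C(C)=C\C)[C@@H]2C)[C@H]3O[C@@]13O[Si](CC)(CC)CC | intermediate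
19 | 3α-angeloyloxy-9β-hydroxy-7βH,10βH-eremophil-11-en-8-one | C=C(C)[C@@H]1C[C@@]2(C)[C@H](CC[C@@H](OC(=O)/C(C)=C\C)[C@@H]2C)[C@@H](O)C1=O | intermediate
20 | 3α-angeloyloxy-9β-senecioyloxy-7βH,10βH-eremophil-11-en-8-one, (1R,3S,4aR,5R,6R,8aS) epimer | C=C(C)[C@@H]1C[C@@]2(C)[C@H](CC[C@@H](OC(=O)/C(C)=C\C)[C@@H]2C)[C@@H](OC(=O)C=C(C)C)C1=O | intermediate
21 | 3α-angeloyloxy-9β-senecioyloxy-7αH,10βH-eremophil-11-en-8-one, (1R,3R,4aR,5R,6R,8aS)-4a,5-dimethyl-6-{[(2Z)-2-methylbut-2-enoyl]oxy}-2-oxo-3-(prop-1-en-2-yl)decahydronaphthalen-1-yl 3-methylbut-2-enoate | C=C(C)[C@H]1C[C@@]2(C)[C@H](CC[C@@H](OC(=O)/C(C)=C\C)[C@@H]2C)[C@@H](OC(=O)C=C(C)C)C1=O | target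

Total step count: 9. Longest linear sequence: 9 steps (1 → 5 → 8 → 11 → 14 → 16 → 17 → 19 → 20 → 21).

Steps most likely to fail

Step 6. The cycloaddition may run through the exo-tether transition state and give the trans-fused decalin, or the unactivated alkene may react so slowly that the silyl dienol ether or the angelate geometry decays first. Fallback: the pericyclic reaction is replaced by a metal-templated [4+2]. Compound 16 is treated with [Rh(coe)2Cl]2 and P(OCH(CF3)2)3 in THF at 55 °C, the rhodium-catalysed cycloisomerisation known for unactivated diene–enes. It forms the same two bonds stepwise (oxidative cyclisation to an allyl rhodacycle, then reductive elimination), so ring fusion is decided in the metallacycle, not by the endo/exo balance, and no high temperature is needed. The fallback sets out from 16 and returns at 17; it makes no new compound (F0).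

Step 9. Under base the isopropenyl double bond may migrate into conjugation with the C8 ketone (γ-protonation of the dienolate) faster than C7 is inverted, or the senecioyl group may shift from O9 to O8 through the C9 enolate. Fallback: kinetic control replaces thermodynamic control. Compound 20 is converted with Me3SiOTf/Et3N (CH2Cl2, −78 °C) into the C7=C8 trimethylsilyl dienol ether F1. Protonolysis at −78 °C (HCl in THF) should deliver the proton to C7 axially from the α face and give 21 directly. The fallback sets out from 20 and returns at 21.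

Step 3. The angeloyl unit may isomerise from Z to E (tigloyl ester) during activation or during acylation of the hindered alcohol. Fallback: the Z double bond is built after the ester bond. Alcohol 8 is esterified (DCC, DMAP, CH2Cl2) with 2-[bis(2,2,2-trifluoroethoxy)phosphoryl]propanoic acid to the phosphonate ester F2. Still–Gennari olefination with acetaldehyde (KN(SiMe3)2, 18-crown-6, THF, −78 °C) should then form the (Z)-2-methylbut-2-enoate in place. The fallback sets out from 8 and returns at 11.

Further compounds
F0 | step 6 | none | none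
F1 | step 9 | 3α-angeloyloxy-9β-senecioyloxy-8-(trimethylsilyloxy)-10βH-eremophila-7,11-diene | C=C(C)C=1C[C@@]2(C)[C@H](CC[C@@H](OC(=O)/C(C)=C\C)[C@@H]2C)[C@@H](OC(=O)C=C(C)C)C=1O[Si](C)(C)C
F2 | step 3 | (3R,4R)-2,3-dimethyloct-1-en-7-yn-4-yl 2-[bis(2,2,2-trifluoroethoxy)phosphoryl]propanoate | C=C(C)[C@@H](C)[C@H](OC(=O)C(C)P(=O)(OCC(F)(F)F)OCC(F)(F)F)CCC#C
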